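The product here is the complex with one exchanged. You want it in the four flasks at 2.5 min, and your hunch is that it climbs with the charge of incoming ligand. We think Sunday's run says otherwise.

| setting | Thursday's | Sunday's | south | north | south-west | east |
|---|---|---|---|---|---|---|
| starting complex | 32 mM | 32 mM | 32 mM | 32 mM | 32 mM | 32 mM |
| incoming ligand | 0.072 equiv | 2 equiv | 0.100 equiv | 0.300 equiv | 1.00 equiv | 3.00 equiv |
| remark | run made earlier | run made earlier |  |  |  |  |
| time |  |  | 2.5 min | 2.5 min | 2.5 min | 2.5 min |

| run | time / s | complex with one exchanged / % |
|---|---|---|
| Thursday's | 15.0 | 1.0 |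
| Thursday's | 30.0 | 1.6 |
| Thursday's | 50.0 | 2.7 |
| Thursday's | 60.0 | 3.5 |
| Thursday's | 80.0 | 4.0 |
| Sunday's | 10.0 | 16.2 |
| Sunday's | 20.0 | 24.5 |
| Sunday's | 40.0 | 31.1 |
| Sunday's | 50.0 | 32.3 |
| Sunday's | 80.0 | 29.9 |

(scatter of a reading: 0.5 percentage points)

- "hardly changes" means that all values lie within two and a half points (for a concentration: within two and a half percent of the largest)

* [complex with one exchanged] at the end for south, north, south-west, east, in this order
* how the row runs (rises, then falls / falls all the way / hardly changes / rises all the way / falls, then rises)

Thursday's run is the cheap one to read. The incoming ligand is the limiting reagent there, so it decays pseudo-first-order. The reading of 4.0% at 80.0 s, held against the charge of 0.072 equiv, gives a ligand half-life τ = 68.4 s, with the scatter of that reading. Sunday's product falls after its highest reading, 32.3% at 50.0 s, so we take it that the product takes ligand too.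

We assume it does so about as fast as the starting complex, so that τ holds throughout. The rate then integrates in closed form to the uptake, the equivalents of ligand spent per complex charged, u = n(1 − 2^(−t/τ)), where n is the charge in equivalents. We further assume that equal uptake means equal product, which turns Sunday's run into a calibration curve.

Its highest reading stands at uptake 0.795, and south-west reaches 0.781, so we read 10.3 mM. North, at 0.234, lies between Sunday's 0.193 and 0.367, and interpolation gives 18.2%, or 5.82 mM. For south we count each ligand spent as product: 2.50 mM. East, at 2.34, lies past Sunday's last uptake of 1.11, so we put it below 9.57 mM.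

The forecast gives 2.3 mM, 5.6 mM, 10 mM and 3.6 mM, so its row rises, then falls, on the ground that “Sunday's product peaks near 32% and then falls, which indicates a second exchange consuming more ligand”. Its south and north lie under ours, and it puts a number on east where we give a bound.

The flasks give 2.27 mM, 5.60 mM, 9.66 mM and 3.91 mM, and the row rises, then falls.

    leaving ligand + starting complex → side product (k = 0.0690 M⁻¹ s⁻¹)
    complex with one exchanged + incoming ligand → over-reaction product (k = 0.290 M⁻¹ s⁻¹)
    complex with one exchanged + incoming ligand ⇌ leaving ligand + complex with two exchanged (K = 1.60, k = 0.130 M⁻¹ s⁻¹)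
    starting complex + incoming ligand ⇌ leaving ligand + complex with one exchanged (K = 10.0, k = 0.320 M⁻¹ s⁻¹)

South-west kept 25% of its incoming ligand at 2.50 min, so it had spent 0.746 equivalents. At 1.25 min in the same flask, τ gives an uptake of 0.532, which falls between Sunday's 0.367 and 0.667. Interpolating there gives 28.1%, and south-west held 28.2%.

(The data were computed with made-up constants.)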